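**Retrosynthetic overview**

1. Target 25 ⇐ bridged lactone 22 (the C-2 carboxyl closed onto the 9-oxygen) + an (E)-propenyl nucleophile. The 9-oxygen comes from iodolactonisation of cycloheptene 20.
2. Cycloheptene 20 ⇐ ring-closing metathesis (C-8=C-9) of diene 19.
3. The cis-α-methylene-γ-lactone ⇐ C-6–C-7 bond between aldehyde 15 and an ester homoenolate (d3) equivalent, the allylindium from dienoate 4. This key step joins two natively electrophilic carbons (aldehyde C and dienoate β-C) and sets C-6 and C-7; C-11 follows by convex-face hydrogenation.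
4. C-1 (quaternary) and C-10 ⇐ Ireland–Claisen rearrangement of the dicrotyl ester of L-tartrate acetonide; the tartrate carbons become C-2, C-1, C-5 and C-6.
5. Ring order: γ-lactone (step 6) → seven-membered carbocycle (step 8) → temporary bridged lactone (step 9, opened in step 11).

Assumption and labels: atoms carry seco-guaiane labels (C-1 carbinol carbon bearing the butenoyl chain C-2 to C-4 and C-15; ring C-5, C-6, C-7, C-8, C-9, C-10; C-14 methyl on C-10; lactone C-11, C-12, C-13), β is the face of the 1-OH, and the target is (1S,5S,6R,7S,9R,10S,11R) in these labels; 6 and 23 are used as the pure (E) isomers.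

**Route**

Step 1
Reactants: 1 acrolein; 2 methyl acrylate
Product: 3 methyl 3-hydroxy-2-methylidenepent-4-enoate (racemic)
Conditions: DABCO (20 mol %), 2 (3 equiv), neat, rt
Reagents that add atoms: none
Why: Morita–Baylis–Hillman reaction in which the DABCO–acrylate zwitterion adds to the aldehyde carbon of acrolein and DABCO is then eliminated; the racemic carbinol centre is destroyed in step 2.

Step 2
Reactants: 3 methyl 3-hydroxy-2-methylidenepent-4-enoate
Product: 4 methyl (2Z)-2-(bromomethyl)penta-2,4-dienoate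
Conditions: PBr3, Et2O, 0 °C
Reagents that add atoms: phosphorus tribromide, BrP(Br)Br
Why: SN2′ bromination of a Baylis–Hillman alcohol, in which bromide enters at the acrylate CH2 with allylic transposition and the fully conjugated dienoate with the vinyl group trans to the ester (2Z) is the thermodynamic isomer.

Step 3
Reactants: 5 dimethyl (4R,5R)-2,2-dimethyl-1,3-dioxolane-4,5-dicarboxylate (dimethyl 2,3-O-isopropylidene-L-tartrate); 6 (2E)-but-2-en-1-ol
Product: 8 bis[(2E)-but-2-en-1-yl] (4R,5R)-2,2-dimethyl-1,3-dioxolane-4,5-dicarboxylate, via mixed methyl crotyl diester 7 (not isolated)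
Conditions: Ti(OiPr)4 (10 mol %), 6 (6 equiv in all, two of them incorporated), toluene, 110 °C, MeOH distilled off
Reagents that add atoms: (2E)-but-2-en-1-ol (second equivalent), C/C=C/CO
Why: Twofold Ti(OiPr)4-catalysed transesterification in one flask, in which the first molecule of 6 exchanges one methyl ester to give 7 and a second molecule of 6 exchanges the other to give 8, each exchange being driven by distilling off methanol, and under these neutral conditions neither tartrate stereocentre can epimerise.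

Step 4
Reactants: 8 bis[(2E)-but-2-en-1-yl] (4R,5R)-2,2-dimethyl-1,3-dioxolane-4,5-dicarboxylate
Product: 13 5-[(2E)-but-2-en-1-yl] 4-methyl (4S,5R)-4-[(2S)-but-3-en-2-yl]-2,2-dimethyl-1,3-dioxolane-4,5-dicarboxylate, via lithium enolate 9 (not isolated), via silyl ketene acetal 10 (not isolated), via trimethylsilyl ester 11 (not isolated), via carboxylic acid 12 (not isolated)
Conditions: LiN(i-Pr)2 (1.05 equiv), THF, −78 °C; Me3SiCl, −78 → 50 °C; then MeOH, Me3SiCHN2, 0 °C
Reagents that add atoms: trimethylsilyldiazomethane, C[Si](C)(C)C=[N+]=[N-]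
Why: Ireland–Claisen rearrangement, in which mono-deprotonation of the twofold-symmetric diester gives the chelated enolate (O–Li syn to the ring oxygen), silylation fixes this geometry, and the chair [3,3] shift of the (E)-crotyl unit takes place on the face anti to the neighbouring ester group so that the quaternary C-1 (S) and C-10 (S) are set in one event, after which methanolysis of the silyl ester and methylation by diazomethane released from Me3SiCHN2 give the methyl ester.

Step 5
Reactants: 13 5-[(2E)-but-2-en-1-yl] 4-methyl (4S,5R)-4-[(2S)-but-3-en-2-yl]-2,2-dimethyl-1,3-dioxolane-4,5-dicarboxylate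
Product: 14 methyl (4S,5R)-4-[(2S)-but-3-en-2-yl]-5-formyl-2,2-dimethyl-1,3-dioxolane-4-carboxylate
Conditions: i-Bu2AlH (1.1 equiv), CH2Cl2, −78 °C; aq KNaC4H4O6 (potassium sodium tartrate) work-up
Reagents that add atoms: none
Why: Partial ester reduction with i-Bu2AlH at −78 °C, where the aluminium hemiacetal of the α-alkoxy ester is stable until work-up and the unhindered crotyl ester reacts far faster than the methyl ester on the quaternary carbon.

Step 6
Reactants: 14 methyl (4S,5R)-4-[(2S)-but-3-en-2-yl]-5-formyl-2,2-dimethyl-1,3-dioxolane-4-carboxylate; 4 methyl (2Z)-2-(bromomethyl)penta-2,4-dienoate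
Product: 17 methyl (2S,3S)-2-[(2S)-but-3-en-2-yl]-3-[(2R,3S)-3-ethenyl-4-methylidene-5-oxooxolan-2-yl]-2,3-dihydroxypropanoate, via dihydroxy aldehyde 15 (not isolated), via hydroxy diester 16 (not isolated)
Conditions: TFA–H2O 9:1, 0 °C → rt, evaporate; In powder, 4, THF–H2O 1:1, rt; then 1 M HCl, 40 °C
Reagents that add atoms: none
Why: Indium-mediated Barbier addition of an ester homoenolate equivalent followed by lactonisation, in which the allylindium species formed from 4 attacks the aldehyde carbon C-6 through its γ-carbon C-7 (the β-carbon of the dienoate, natively an acceptor position), the free 5-OH released by acetonide hydrolysis chelates indium so that the new carbinol is formed syn to O-5 (6R), the (Z)-configured reagent reacts through a chair transition state to give the 6,7-syn adduct (7S), and acid then closes the cis-disubstituted α-methylene-γ-lactone with the unhindered ester.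

Step 7
Reactants: 17 methyl (2S,3S)-2-[(2S)-but-3-en-2-yl]-3-[(2R,3S)-3-ethenyl-4-methylidene-5-oxooxolan-2-yl]-2,3-dihydroxypropanoate; 18 2-methylpropanoyl chloride
Product: 19 methyl (2S,3S)-2-[(2S)-but-3-en-2-yl]-3-[(2R,3S)-3-ethenyl-4-methylidene-5-oxooxolan-2-yl]-2-hydroxy-3-[(2-methylpropanoyl)oxy]propanoate
Conditions: pyridine, DMAP (10 mol %), CH2Cl2, 0 °C → rt
Reagents that add atoms: none
Why: DMAP-catalysed acylation of the only secondary hydroxyl group, the tertiary 1-OH flanked by the ester being unreactive under these conditions.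

Step 8
Reactants: 19 methyl (2S,3S)-2-[(2S)-but-3-en-2-yl]-3-[(2R,3S)-3-ethenyl-4-methylidene-5-oxooxolan-2-yl]-2-hydroxy-3-[(2-methylpropanoyl)oxy]propanoate
Product: 20 methyl (3aS,6S,7S,8S,8aR)-7-hydroxy-6-methyl-3-methylidene-8-[(2-methylpropanoyl)oxy]-2-oxo-3,3a,6,7,8,8a-hexahydro-2H-cyclohepta[b]furan-7-carboxylate
Conditions: second-generation Grubbs catalyst (5 mol %), CH2Cl2 (2 mM), 40 °C
Reagents that add atoms: none
Why: Ring-closing metathesis of the two monosubstituted vinyl groups, which are held cis on the lactone and close the seven-membered ring (C-8=C-9) with loss of ethene, while the electron-poor 1,1-disubstituted methylene group is a much poorer partner.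

Step 9
Reactants: 20 methyl (3aS,6S,7S,8S,8aR)-7-hydroxy-6-methyl-3-methylidene-8-[(2-methylpropanoyl)oxy]-2-oxo-3,3a,6,7,8,8a-hexahydro-2H-cyclohepta[b]furan-7-carboxylate
Product: 21 7,5-lactone of (3aS,4S,5S,6S,7S,8S,8aR)-5,7-dihydroxy-4-iodo-6-methyl-3-methylidene-8-[(2-methylpropanoyl)oxy]-2-oxooctahydro-2H-cyclohepta[b]furan-7-carboxylic acid (8β-iodo bis-lactone; C-2 carboxyl bridged to the 9α-oxygen)
Conditions: I2 (3 equiv), MeCN, 0 °C → rt, dark
Reagents that add atoms: iodine, II
Why: Iodolactonisation with ester participation, in which the carbonyl oxygen of the α-face C-2 ester attacks C-9 of the iodonium ion in a 5-exo anti addition and iodide removes the methyl group, so that the 9-oxygen is delivered cis to C-2 (the 9α configuration, relayed from C-1) and iodine ends on C-8.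

Step 10
Reactants: 21 8β-iodo bis-lactone
Product: 22 7,5-lactone of (3R,3aS,5R,6S,7S,8S,8aR)-5,7-dihydroxy-3,6-dimethyl-8-[(2-methylpropanoyl)oxy]-2-oxooctahydro-2H-cyclohepta[b]furan-7-carboxylic acid
Conditions: H2 (1 atm), Pd/C (10 wt %), NaOAc, EtOAc–EtOH, rt
Reagents that add atoms: none
Why: Heterogeneous hydrogenation and hydrogenolysis in one operation, in which the C–I bond is cleaved and hydrogen adds to the exocyclic methylene from the convex face of the cis-fused lactone (the face of H-6 and H-7), placing the new methyl group on the concave face (11R).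

Step 11
Reactants: 22 bis-lactone; 23 (1E)-1-bromoprop-1-ene
Product: 25 (3R,3aS,5R,6S,7S,8S,8aR)-7-[(2E)-but-2-enoyl]-5,7-dihydroxy-3,6-dimethyl-2-oxooctahydro-2H-cyclohepta[b]furan-8-yl 2-methylpropanoate, via bridged lactol 24 (not isolated)
Conditions: 23 (2.2 equiv), t-BuLi (2 equiv per 23), Et2O, −78 °C; MgBr2·OEt2; then 22, THF, −78 → −40 °C; aq NH4Cl
Reagents that add atoms: none
Why: Mono-addition of an alkenyl Grignard reagent to a lactone as in the conversion of aldonolactones into ketoses, in which the first equivalent deprotonates the 1-OH, the magnesium alkoxide chelates and activates only the adjacent bridged lactone carbonyl while the fused lactone and the hindered isobutyrate do not react at −78 to −40 °C, the chelated tetrahedral adduct resists a second addition, and on work-up lactol 24 opens to the conjugated (E)-enone with release of the 9α-hydroxyl.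

**Compound list**

1 | acrolein | C=CC=O | starting material
2 | methyl acrylate | C=CC(=O)OC | starting material
3 | methyl 3-hydroxy-2-methylidenepent-4-enoate (racemic) | C=CC(O)C(=C)C(=O)OC | intermediate
4 | methyl (2Z)-2-(bromomethyl)penta-2,4-dienoate | COC(=O)/C(CBr)=C/C=C | intermediate
5 | dimethyl (4R,5R)-2,2-dimethyl-1,3-dioxolane-4,5-dicarboxylate | COC(=O)[C@@H]1OC(C)(C)O[C@H]1C(=O)OC | starting material
6 | (2E)-but-2-en-1-ol | C/C=C/CO | starting material
7 | 4-[(2E)-but-2-en-1-yl] 5-methyl (4R,5R)-2,2-dimethyl-1,3-dioxolane-4,5-dicarboxylate (mixed methyl crotyl diester) | C/C=C/COC(=O)[C@@H]1OC(C)(C)O[C@H]1C(=O)OC | intermediate (not isolated)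
8 | bis[(2E)-but-2-en-1-yl] (4R,5R)-2,2-dimethyl-1,3-dioxolane-4,5-dicarboxylate | C/C=C/COC(=O)[C@@H]1OC(C)(C)O[C@H]1C(=O)OC/C=C/C | intermediate
9 | lithium enolate of 8 (O–Li cis to the ring oxygen) | [Li+].C/C=C/CO/C([O-])=C1/OC(C)(C)O[C@H]1C(=O)OC/C=C/C | intermediate (not isolated)
10 | (2E)-but-2-en-1-yl (4Z,5R)-4-{[(2E)-but-2-en-1-yloxy](trimethylsilyloxy)methylidene}-2,2-dimethyl-1,3-dioxolane-5-carboxylate | C/C=C/CO/C(O[Si](C)(C)C)=C1/OC(C)(C)O[C@H]1C(=O)OC/C=C/C | intermediate (not isolated)
11 | trimethylsilyl ester of acid 12 | C[Si](C)(C)OC(=O)[C@@]1([C@@H](C)C=C)OC(C)(C)O[C@H]1C(=O)OC/C=C/C | intermediate (not isolated)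
12 | (4S,5R)-4-[(2S)-but-3-en-2-yl]-5-{[(2E)-but-2-en-1-yloxy]carbonyl}-2,2-dimethyl-1,3-dioxolane-4-carboxylic acid | OC(=O)[C@@]1([C@@H](C)C=C)OC(C)(C)O[C@H]1C(=O)OC/C=C/C | intermediate (not isolated)
13 | 5-[(2E)-but-2-en-1-yl] 4-methyl (4S,5R)-4-[(2S)-but-3-en-2-yl]-2,2-dimethyl-1,3-dioxolane-4,5-dicarboxylate | COC(=O)[C@@]1([C@@H](C)C=C)OC(C)(C)O[C@H]1C(=O)OC/C=C/C | intermediate
14 | methyl (4S,5R)-4-[(2S)-but-3-en-2-yl]-5-formyl-2,2-dimethyl-1,3-dioxolane-4-carboxylate | COC(=O)[C@@]1([C@@H](C)C=C)OC(C)(C)O[C@H]1C=O | intermediate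
15 | methyl (2S,3R)-2-[(2S)-but-3-en-2-yl]-2,3-dihydroxy-4-oxobutanoate | COC(=O)[C@](O)([C@@H](C)C=C)[C@@H](O)C=O | intermediate (not isolated)
16 | dimethyl (2S,3S,4R,5S)-2-[(2S)-but-3-en-2-yl]-5-ethenyl-2,3,4-trihydroxy-6-methylideneheptanedioate | COC(=O)[C@](O)([C@@H](C)C=C)[C@@H](O)[C@H](O)[C@@H](C=C)C(=C)C(=O)OC | intermediate (not isolated)
17 | methyl (2S,3S)-2-[(2S)-but-3-en-2-yl]-3-[(2R,3S)-3-ethenyl-4-methylidene-5-oxooxolan-2-yl]-2,3-dihydroxypropanoate | COC(=O)[C@](O)([C@@H](C)C=C)[C@@H](O)[C@@H]1OC(=O)C(=C)[C@@H]1C=C | intermediate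
18 | 2-methylpropanoyl chloride | CC(C)C(Cl)=O | starting material
19 | methyl (2S,3S)-2-[(2S)-but-3-en-2-yl]-3-[(2R,3S)-3-ethenyl-4-methylidene-5-oxooxolan-2-yl]-2-hydroxy-3-[(2-methylpropanoyl)oxy]propanoate | COC(=O)[C@](O)([C@@H](C)C=C)[C@@H](OC(=O)C(C)C)[C@@H]1OC(=O)C(=C)[C@@H]1C=C | intermediate
20 | methyl (3aS,6S,7S,8S,8aR)-7-hydroxy-6-methyl-3-methylidene-8-[(2-methylpropanoyl)oxy]-2-oxo-3,3a,6,7,8,8a-hexahydro-2H-cyclohepta[b]furan-7-carboxylate | COC(=O)[C@]1(O)[C@@H](C)C=C[C@@H]2[C@@H](OC(=O)C2=C)[C@@H]1OC(=O)C(C)C | intermediate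
21 | 7,5-lactone of (3aS,4S,5S,6S,7S,8S,8aR)-5,7-dihydroxy-4-iodo-6-methyl-3-methylidene-8-[(2-methylpropanoyl)oxy]-2-oxooctahydro-2H-cyclohepta[b]furan-7-carboxylic acid | O=C3[C@]1(O)[C@@H](C)[C@H](O3)[C@@H](I)[C@@H]2[C@@H](OC(=O)C2=C)[C@@H]1OC(=O)C(C)C | intermediate
22 | 7,5-lactone of (3R,3aS,5R,6S,7S,8S,8aR)-5,7-dihydroxy-3,6-dimethyl-8-[(2-methylpropanoyl)oxy]-2-oxooctahydro-2H-cyclohepta[b]furan-7-carboxylic acid | O=C3[C@]1(O)[C@@H](C)[C@H](O3)C[C@@H]2[C@@H](OC(=O)[C@@H]2C)[C@@H]1OC(=O)C(C)C | intermediate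
23 | (1E)-1-bromoprop-1-ene | C/C=C/Br | starting material
24 | bridged lactol (hemiketal between C-2 and the 9-oxygen; ring-chain tautomer of 25, C-2 configuration undefined) | C/C=C/C3(O)[C@]1(O)[C@@H](C)[C@H](O3)C[C@@H]2[C@@H](OC(=O)[C@@H]2C)[C@@H]1OC(=O)C(C)C | intermediate (not isolated)
25 | (3R,3aS,5R,6S,7S,8S,8aR)-7-[(2E)-but-2-enoyl]-5,7-dihydroxy-3,6-dimethyl-2-oxooctahydro-2H-cyclohepta[b]furan-8-yl 2-methylpropanoate | C/C=C/C(=O)[C@]1(O)[C@@H](C)[C@H](O)C[C@@H]2[C@@H](OC(=O)[C@@H]2C)[C@@H]1OC(=O)C(C)C | target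

**Step count and risks**

Total step count: 11 (two steps for bromide 4, nine in the main line). Longest linear sequence: 9 steps (steps 3 to 11, from 5).

The three steps most likely to fail:

Step 4 (Ireland–Claisen rearrangement). The tartrate enolate can suffer β-elimination of the dioxolane oxygen, mono-enolisation of the diester may not be clean, and the ketene acetal geometry fixes C-10. The fallback sets out from 5 and 6 and comes back at 14. Alcohol 6 is acylated with methyl chloroformate and pyridine to (2E)-but-2-en-1-yl methyl carbonate F1. Diester 5 is deprotonated (LiN(i-Pr)2, THF, −78 °C) to the lithium enolate of 5 F2 and silylated to methyl (4Z,5R)-4-[methoxy(trimethylsilyloxy)methylidene]-2,2-dimethyl-1,3-dioxolane-5-carboxylate F3. An intermolecular, branched-selective iridium-catalysed allylic alkylation of F3 with F1 ([Ir(cod)Cl]2 and a Feringa-type phosphoramidite ligand, THF, rt) then forms the C-1–C-10 bond. The ligand enantiomer is chosen to set C-10 as S, and the dioxolane again directs the allyl group trans to the neighbouring ester. The product is dimethyl (4S,5R)-4-[(2S)-but-3-en-2-yl]-2,2-dimethyl-1,3-dioxolane-4,5-dicarboxylate F4. i-Bu2AlH at −78 °C then reduces the less hindered ester of F4 to aldehyde 14.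

Step 6 (key homoenolate-equivalent addition). The allylindium from 4 is a pentadienyl species and could react at its vinyl terminus, the 6,7-syn preference could erode, and chelation by the free 5-OH must beat the non-chelated pathway. The fallback sets out from 4 and from the protected aldehyde 14 and comes back to the route at 16. Bromide 4 is converted with Bu3SnLi (THF, −78 °C) into methyl (2Z)-2-[(tributylstannyl)methyl]penta-2,4-dienoate F5. F5 is then added to 14 under MgBr2·OEt2 chelation (CH2Cl2, −20 °C). This is a Lewis-acid-mediated, open-transition-state allylstannane addition of the Keck type: the chelate through the dioxolane oxygen should give 5,6-syn, and the γ-substituted stannane 6,7-syn. The product is the acetonide-protected adduct methyl (4S,5S)-4-[(2S)-but-3-en-2-yl]-5-[(1R,2S)-2-ethenyl-1-hydroxy-3-(methoxycarbonyl)but-3-en-1-yl]-2,2-dimethyl-1,3-dioxolane-4-carboxylate F6. Aqueous TFA removes the acetonide to give 16, which lactonises to 17 as in the route.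

Step 11 (chemoselective propenyl addition). Three ester carbonyls are present, and the argument for the bridged α-alkoxide lactone rests on chelation activation; the basic conditions also threaten C-11. The fallback sets out from 22 and comes back at lactol 24. Compound 22 is treated with LiN(i-Pr)2 (3.3 equiv) and Me3SiCl at −78 °C to give the tris(trimethylsilyl) derivative of 22 F7. In F7 the 1-OH is a silyl ether and both enolisable esters (fused lactone and isobutyrate) are masked as silyl ketene acetals. (E)-Prop-1-enyllithium made from 23 can then attack only the bridged lactone. Dilute aqueous acid strips the three silyl groups and re-protonates C-11 from the convex face (11R), giving 24 and hence 25.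

**Further compounds**

F1 | step 4 | (2E)-but-2-en-1-yl methyl carbonate | C/C=C/COC(=O)OC
F2 | step 4 | lithium enolate of 5 (O–Li cis to the ring oxygen) | [Li+].CO/C([O-])=C1/OC(C)(C)O[C@H]1C(=O)OC
F3 | step 4 | methyl (4Z,5R)-4-[methoxy(trimethylsilyloxy)methylidene]-2,2-dimethyl-1,3-dioxolane-5-carboxylate | CO/C(O[Si](C)(C)C)=C1/OC(C)(C)O[C@H]1C(=O)OC
F4 | step 4 | dimethyl (4S,5R)-4-[(2S)-but-3-en-2-yl]-2,2-dimethyl-1,3-dioxolane-4,5-dicarboxylate | COC(=O)[C@@]1([C@@H](C)C=C)OC(C)(C)O[C@H]1C(=O)OC
F5 | step 6 | methyl (2Z)-2-[(tributylstannyl)methyl]penta-2,4-dienoate | COC(=O)/C(C[Sn](CCCC)(CCCC)CCCC)=C/C=C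
F6 | step 6 | methyl (4S,5S)-4-[(2S)-but-3-en-2-yl]-5-[(1R,2S)-2-ethenyl-1-hydroxy-3-(methoxycarbonyl)but-3-en-1-yl]-2,2-dimethyl-1,3-dioxolane-4-carboxylate | COC(=O)[C@@]1([C@@H](C)C=C)OC(C)(C)O[C@H]1[C@H](O)[C@@H](C=C)C(=C)C(=O)OC
F7 | step 11 | tris(trimethylsilyl) derivative of 22 (1-O-silyl ether; silyl ketene acetals of the fused lactone and of the isobutyrate) | O=C3[C@]1(O[Si](C)(C)C)[C@@H](C)[C@H](O3)C[C@@H]2[C@@H](OC(O[Si](C)(C)C)=C2C)[C@@H]1OC(O[Si](C)(C)C)=C(C)C
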